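The cyclopentane of the octahydrocyclopenta[c]pyridine core is cut at C7–C7a and C4a–C5. N2 is flanked by the methylenes C1 and C3 and C4 can be carried as a ketone, so the piperidine ring is a furfurylamine-derived dihydropyridinone (4) with C4a=C7a as its enone; C5, C6 and C7 with its methyl come from the silylated allylic acetate 7, a methyl-trimethylenemethane precursor. One palladium-catalysed asymmetric [3+2] cycloaddition joins them, closes the cyclopentane cis-fused, sets C4a and C7a and leaves C6 as a methylene distinct from the C4 carbonyl. The tyrosol- and geranyl-derived half-ester acid is attached last by Mitsunobu inversion at C6.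

Key step: step 6

Remark on the structure: in the target H4, H4a and H7a are cis, the 7-methyl and the C6 ester oxygen lie cis on the convex face, and the two cyclohexane hydroxyls are trans; cyclopenta[c]pyridine numbering is used throughout.
Assumption: which antipode of the phosphoramidite gives the (4aS,7aR) series in step 6 cannot be predicted and is settled by a first run with each antipode; but-2-yn-1-ol, geranyl acetate and tyrosol are bought.

Step 1
Reactants: 1 furfurylamine
Product: 2 methyl (furan-2-ylmethyl)carbamate
Conditions: ClCO2Me, Et3N, CH2Cl2, 0 °C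
Reagents that add atoms: methyl chloroformate COC(=O)Cl
Why: Schotten–Baumann-type N-acylation of a primary amine with a chloroformate is reliable and installs the carbamate whose carbonyl carbon later becomes the N-methyl group.

Step 2
Reactants: 2 methyl (furan-2-ylmethyl)carbamate
Product: 3 methyl 6-hydroxy-3-oxo-3,6-dihydropyridine-1(2H)-carboxylate
Conditions: NBS, NaHCO3, THF/H2O (4:1), 0 °C
Reagents that add atoms: water O
Why: Aza-Achmatowicz oxidative ring expansion, in which bromonium-induced hydration of the furan gives a cis-enedione whose aldehyde is captured by the carbamate nitrogen as a cyclic hemiaminal, is well established for N-acyl furfurylamines, and the racemic hemiaminal carbon is removed in step 3.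

Step 3
Reactants: 3 methyl 6-hydroxy-3-oxo-3,6-dihydropyridine-1(2H)-carboxylate
Product: 4 methyl 3-oxo-3,6-dihydropyridine-1(2H)-carboxylate
Conditions: Et3SiH, BF3·OEt2, CH2Cl2, −78 → 0 °C
Reagents that add atoms: none
Why: Lewis-acid ionisation of the hemiaminal gives an N-acyliminium ion that triethylsilane reduces at the former hemiaminal carbon (ionic reduction), a standard follow-up to the aza-Achmatowicz reaction that leaves the conjugated enone untouched.

Step 4
Reactants: 5 but-2-yn-1-ol
Product: 6 (Z)-2-[(trimethylsilyl)methyl]but-2-en-1-ol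
Conditions: Me3SiCH2MgCl (3 equiv), CuI (copper monoiodide, 10 mol%), THF/Et2O, 0 → 40 °C; aq NH4Cl
Reagents that add atoms: (trimethylsilyl)methylmagnesium chloride C[Si](C)(C)C[Mg]Cl
Why: Copper-catalysed anti-carbomagnesiation of the propargylic alkoxide puts the silylmethyl group on the carbon next to the carbinol and magnesium on the distal carbon within a five-membered chelate, so protonolysis should give the (Z)-allylic alcohol with the methyl cis to the silylmethyl group.

Step 5
Reactants: 6 (Z)-2-[(trimethylsilyl)methyl]but-2-en-1-ol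
Product: 7 (Z)-2-[(trimethylsilyl)methyl]but-2-en-1-yl acetate
Conditions: Ac2O, pyridine, DMAP (cat.), CH2Cl2, 0 → 23 °C
Reagents that add atoms: acetic anhydride CC(=O)OC(C)=O
Why: Routine DMAP-catalysed acetylation of a primary allylic alcohol supplies the ionisable leaving group of the donor without touching the allylsilane.

Step 6
Reactants: 4 methyl 3-oxo-3,6-dihydropyridine-1(2H)-carboxylate; 7 (Z)-2-[(trimethylsilyl)methyl]but-2-en-1-yl acetate
Product: 8 methyl (4aS,7R,7aR)-7-methyl-6-methylidene-4-oxooctahydro-2H-cyclopenta[c]pyridine-2-carboxylate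
Conditions: Pd2(dba)3·CHCl3 (2.5 mol%), BINOL-derived phosphoramidite of trans-2,5-di(2-naphthyl)pyrrolidine (one antipode, 10 mol%), toluene, 23 → 45 °C
Reagents that add atoms: none
Why: Proposed new method: zerovalent palladium bearing the phosphoramidite ionises the allylic acetate of 7 and the released acetate removes the silyl group, giving a zwitterionic η3 palladium–trimethylenemethane complex that equilibrates to the isomer whose methyl-bearing carbon is the free nucleophilic terminus; this carbon adds to the β-carbon C7a of enone 4 and the resulting C4a enolate then alkylates a terminus of the cationic π-allyl unit. The closest known reactions are palladium-catalysed trimethylenemethane [3+2] cycloadditions to cyclic enones with achiral ligands, their phosphoramidite-controlled asymmetric variants on acyclic or doubly activated acceptors, and racemic additions of alkyl-substituted donors, which have not been combined on a heterocyclic enone. The cyclopentane is closed by a 5-(enolexo)-exo-tet alkylation of the enolate at the allyl terminus with palladium leaving outside the ring, and since both bonds form on one face of the six-membered ring the fusion must be cis. C7a is set by the ligand, which alone differentiates the faces of the flat, achiral enone; C4a follows from C7a through the cis fusion; C7 depends on the orientation of the methyl-bearing terminus during conjugate addition and is not relied on, because it becomes epimerisable next to the C6 ketone and is fixed in step 10. The step needs conjugate instead of carbonyl addition, bonding of the substituted donor terminus to C7a and high facial selectivity: the soft, unhindered β-carbon of the enone favours 1,4-attack, substituted donors react through their substituted carbon, and the resulting exocyclic methylene stays chemically distinct from the C4 ketone.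

Step 7
Reactants: 8 methyl (4aS,7R,7aR)-7-methyl-6-methylidene-4-oxooctahydro-2H-cyclopenta[c]pyridine-2-carboxylate
Product: 9 methyl (4S,4aS,7R,7aR)-4-hydroxy-4,7-dimethyl-6-methylideneoctahydro-2H-cyclopenta[c]pyridine-2-carboxylate
Conditions: MeMgBr, LaCl3·2LiCl, THF, −78 → 0 °C
Reagents that add atoms: methylmagnesium bromide C[Mg]Br
Why: Grignard 1,2-addition to the ketone, with LaCl3·2LiCl as Lewis acid to suppress enolisation at C4a, should occur from the convex face of the cis-fused bicycle so that the new methyl is cis to H4a and the hydroxyl lies on the concave face (4S), the carbamate being too unreactive to compete at low temperature.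

Step 8
Reactants: 9 methyl (4S,4aS,7R,7aR)-4-hydroxy-4,7-dimethyl-6-methylideneoctahydro-2H-cyclopenta[c]pyridine-2-carboxylate
Product: 11 methyl (4S,4aS,7R,7aS)-4-hydroxy-4,7-dimethyl-6-oxooctahydro-2H-cyclopenta[c]pyridine-2-carboxylate, via spiro-ozonide 10 (not isolated)
Conditions: O3, CH2Cl2, −78 °C; then PPh3, −78 → 23 °C
Reagents that add atoms: ozone [O-][O+]=O
Why: Ozonolysis with reductive work-up cleaves the only alkene, the 1,1-disubstituted C6 methylene, to the cyclopentanone and leaves the tertiary alcohol, the carbamate and all stereocentres untouched.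

Step 9
Reactants: 11 methyl (4S,4aS,7R,7aS)-4-hydroxy-4,7-dimethyl-6-oxooctahydro-2H-cyclopenta[c]pyridine-2-carboxylate
Product: 12 methyl (4aS,7R,7aS)-4,7-dimethyl-6-oxo-1,4a,5,6,7,7a-hexahydro-2H-cyclopenta[c]pyridine-2-carboxylate
Conditions: Burgess reagent (MeO2CN(−)SO2N(+)Et3), toluene, 60 °C
Reagents that add atoms: none
Why: Burgess dehydration is a syn elimination through a cyclic sulfamate transition state, and because the hydroxyl is trans to H4a only hydrogens on C3 or on the new methyl are syn-disposed, so the more substituted, nitrogen-conjugated C3=C4 enecarbamate is expected and the C4a stereocentre cannot be lost.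

Step 10
Reactants: 12 methyl (4aS,7R,7aS)-4,7-dimethyl-6-oxo-1,4a,5,6,7,7a-hexahydro-2H-cyclopenta[c]pyridine-2-carboxylate
Product: 13 methyl (4S,4aR,7R,7aS)-4,7-dimethyl-6-oxooctahydro-2H-cyclopenta[c]pyridine-2-carboxylate
Conditions: H2 (3 atm), Pd/C (palladium on carbon), MeOH, 23 °C; filter; then NaOMe (0.1 equiv), MeOH, 23 °C
Reagents that add atoms: none
Why: Heterogeneous hydrogenation of the enecarbamate delivers hydrogen to C4 from the convex face, anti to the C4a–C5 bond, which places H4 cis to H4a and the methyl on the concave face (4S), and the following catalytic methoxide treatment equilibrates C7 through the C6 enolate to the more stable epimer with the methyl on the convex face, trans to C1.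

Step 11
Reactants: 13 methyl (4S,4aR,7R,7aS)-4,7-dimethyl-6-oxooctahydro-2H-cyclopenta[c]pyridine-2-carboxylate
Product: 14 (4S,4aR,6R,7R,7aS)-2,4,7-trimethyloctahydro-1H-cyclopenta[c]pyridin-6-ol
Conditions: LiAlH4, THF, −78 → 0 °C, then 66 °C
Reagents that add atoms: none
Why: Hydride reduction with LiAlH4 attacks the C6 ketone from the convex face at low temperature, giving the concave (6R) alcohol trans to the 7-methyl, and on heating converts the methyl carbamate into the N-methyl group, so one reagent sets C6 and unmasks the tertiary amine.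

Step 12
Reactants: 15 tyrosol
Product: 16 4-hydroxy-4-(2-hydroxyethyl)cyclohexa-2,5-dien-1-one
Conditions: PhI(OAc)2, MeCN/H2O (3:1), 0 °C
Reagents that add atoms: water O
Why: Oxidative dearomatisation of a para-alkylphenol with PhI(OAc)2 in aqueous acetonitrile traps the phenoxenium-type intermediate with water at the para position to give the para-quinol, and under these nearly neutral conditions the primary alcohol should not add to the dienone.

Step 13
Reactants: 16 4-hydroxy-4-(2-hydroxyethyl)cyclohexa-2,5-dien-1-one
Product: 17 4-hydroxy-4-(2-hydroxyethyl)cyclohexan-1-one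
Conditions: H2 (1 atm), Pd/C (palladium on carbon), EtOAc, 23 °C
Reagents that add atoms: none
Why: Catalytic hydrogenation over Pd/C in a neutral aprotic solvent saturates both enone double bonds and keeps the tertiary hydroxyl and the ketone.

Step 14
Reactants: 17 4-hydroxy-4-(2-hydroxyethyl)cyclohexan-1-one
Product: 18 1-(2-hydroxyethyl)cyclohexane-r-1,t-4-diol
Conditions: LiBH(s-Bu)3 (3.5 equiv), THF, −78 °C; then NaOH, H2O2, 0 °C
Reagents that add atoms: none
Why: In this diastereoselective ketone reduction the bulky hydride attacks from the equatorial direction in the conformer that holds the hydroxyethyl chain equatorial and the tertiary hydroxyl axial, so the new hydroxyl should be axial and hence trans to the tertiary hydroxyl, and diastereomeric purity is secured by chromatography at this small-fragment stage.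

Step 15
Reactants: 19 geranyl acetate
Product: 20 (2E,6E)-8-hydroxy-3,7-dimethylocta-2,6-dien-1-yl acetate
Conditions: SeO2 (cat.), t-BuOOH, salicylic acid (cat.), CH2Cl2, 23 °C
Reagents that add atoms: tert-butyl hydroperoxide CC(C)(C)OO
Why: Riley-type allylic oxidation proceeds by an ene reaction and a [2,3]-sigmatropic shift at the more electron-rich, remote trisubstituted alkene and hydroxylates its (E)-methyl group selectively.

Step 16
Reactants: 20 (2E,6E)-8-hydroxy-3,7-dimethylocta-2,6-dien-1-yl acetate
Product: 22 (2E,6E)-8-acetoxy-2,6-dimethylocta-2,6-dienoic acid, via acetoxy enal 21 (not isolated)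
Conditions: TEMPO (cat.), PhI(OAc)2, CH2Cl2, 23 °C; then NaClO2, NaH2PO4, 2-methyl-2-butene, t-BuOH/H2O, 23 °C
Reagents that add atoms: sodium chlorite [Na+].[O-]Cl=O
Why: TEMPO/PhI(OAc)2 oxidises the primary allylic alcohol to the enal without double-bond isomerisation and the Pinnick oxidation, with 2-methyl-2-butene as hypochlorite scavenger, then gives the acid with the (E) geometry retained.

Step 17
Reactants: 22 (2E,6E)-8-acetoxy-2,6-dimethylocta-2,6-dienoic acid; 18 1-(2-hydroxyethyl)cyclohexane-r-1,t-4-diol
Product: 23 2-(r-1,t-4-dihydroxycyclohexyl)ethyl (2E,6E)-8-acetoxy-2,6-dimethylocta-2,6-dienoate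
Conditions: PPh3, DIAD, THF, 0 → 23 °C
Reagents that add atoms: none
Why: In the Mitsunobu esterification only the primary hydroxyl of 18 is activated at a useful rate, the axial secondary and the tertiary hydroxyl being far slower, and since the acid itself is never activated its conjugated double bond cannot migrate.

Step 18
Reactants: 23 2-(r-1,t-4-dihydroxycyclohexyl)ethyl (2E,6E)-8-acetoxy-2,6-dimethylocta-2,6-dienoate
Product: 24 2-[t-4-(tert-butyldimethylsilyloxy)-r-1-hydroxycyclohexyl]ethyl (2E,6E)-8-acetoxy-2,6-dimethylocta-2,6-dienoate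
Conditions: TBSCl, imidazole, DMF, 23 → 40 °C
Reagents that add atoms: tert-butyldimethylsilyl chloride CC(C)(C)[Si](C)(C)Cl
Why: Silyl ether formation protects the remaining secondary hydroxyl, which would otherwise compete in the later Mitsunobu step, while the tertiary hydroxyl is too hindered to react.

Step 19
Reactants: 24 2-[t-4-(tert-butyldimethylsilyloxy)-r-1-hydroxycyclohexyl]ethyl (2E,6E)-8-acetoxy-2,6-dimethylocta-2,6-dienoate
Product: 25 2-[t-4-(tert-butyldimethylsilyloxy)-r-1-hydroxycyclohexyl]ethyl (2E,6E)-8-hydroxy-2,6-dimethylocta-2,6-dienoate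
Conditions: K2CO3 (cat.), MeOH, 0 °C
Reagents that add atoms: none
Why: Carbonate-catalysed methanolysis (transesterification) removes the primary allylic acetate much faster than it attacks the hindered, conjugated α-methyl enoate, and the silyl ether is stable to these conditions.

Step 20
Reactants: 25 2-[t-4-(tert-butyldimethylsilyloxy)-r-1-hydroxycyclohexyl]ethyl (2E,6E)-8-hydroxy-2,6-dimethylocta-2,6-dienoate
Product: 27 (2E,6E)-8-{2-[t-4-(tert-butyldimethylsilyloxy)-r-1-hydroxycyclohexyl]ethoxy}-3,7-dimethyl-8-oxoocta-2,6-dienoic acid, via enal ester 26 (not isolated)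
Conditions: TEMPO (cat.), PhI(OAc)2, CH2Cl2, 23 °C; then NaClO2, NaH2PO4, 2-methyl-2-butene, t-BuOH/H2O, 23 °C
Reagents that add atoms: sodium chlorite [Na+].[O-]Cl=O
Why: The same TEMPO/PhI(OAc)2 oxidation followed by Pinnick oxidation converts the (E)-allylic alcohol into the (E)-3-methyl-2-enoic acid, the silyl ether, the tertiary alcohol and the existing ester being inert to both oxidants.

Step 21
Reactants: 14 (4S,4aR,6R,7R,7aS)-2,4,7-trimethyloctahydro-1H-cyclopenta[c]pyridin-6-ol; 27 (2E,6E)-8-{2-[t-4-(tert-butyldimethylsilyloxy)-r-1-hydroxycyclohexyl]ethoxy}-3,7-dimethyl-8-oxoocta-2,6-dienoic acid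
Product: 28 1-{2-[t-4-(tert-butyldimethylsilyloxy)-r-1-hydroxycyclohexyl]ethyl} 8-[(4S,4aR,6S,7R,7aS)-2,4,7-trimethyloctahydro-1H-cyclopenta[c]pyridin-6-yl] (2E,6E)-2,6-dimethylocta-2,6-dienedioate
Conditions: PPh3, DIAD, THF, 0 → 23 °C
Reagents that add atoms: none
Why: Mitsunobu esterification activates the concave C6 hydroxyl of 14 as an alkoxyphosphonium ion that the carboxylate of 27 displaces from the convex face with inversion (6R to 6S), placing the ester cis to the 7-methyl, while the tertiary amine, the tertiary alcohol and the silyl ether do not interfere.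

Step 22
Reactants: 28 1-{2-[t-4-(tert-butyldimethylsilyloxy)-r-1-hydroxycyclohexyl]ethyl} 8-[(4S,4aR,6S,7R,7aS)-2,4,7-trimethyloctahydro-1H-cyclopenta[c]pyridin-6-yl] (2E,6E)-2,6-dimethylocta-2,6-dienedioate
Product: 29 1-[2-(r-1,t-4-dihydroxycyclohexyl)ethyl] 8-[(4S,4aR,6S,7R,7aS)-2,4,7-trimethyloctahydro-1H-cyclopenta[c]pyridin-6-yl] (2E,6E)-2,6-dimethylocta-2,6-dienedioate
Conditions: HF·pyridine, pyridine, THF, 0 → 23 °C
Reagents that add atoms: none
Why: Fluoride-mediated desilylation with buffered HF·pyridine cleaves the secondary silyl ether without hydrolysing or migrating either ester and without epimerising any centre, which should deliver the target.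

Compound list
1 | furfurylamine | NCc1ccco1 | starting material
2 | methyl (furan-2-ylmethyl)carbamate | COC(=O)NCc1ccco1 | intermediate
3 | methyl 6-hydroxy-3-oxo-3,6-dihydropyridine-1(2H)-carboxylate (racemic hemiaminal) | COC(=O)N1CC(=O)C=CC1O | intermediate
4 | methyl 3-oxo-3,6-dihydropyridine-1(2H)-carboxylate | COC(=O)N1CC=CC(=O)C1 | intermediate
5 | but-2-yn-1-ol | CC#CCO | starting material
6 | (Z)-2-[(trimethylsilyl)methyl]but-2-en-1-ol | C/C=C(\C[Si](C)(C)C)CO | intermediate
7 | (Z)-2-[(trimethylsilyl)methyl]but-2-en-1-yl acetate | C/C=C(\C[Si](C)(C)C)COC(C)=O | intermediate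
8 | methyl (4aS,7R,7aR)-7-methyl-6-methylidene-4-oxooctahydro-2H-cyclopenta[c]pyridine-2-carboxylate (cis-fused, 7-methyl on the convex face) | C=C1C[C@H]2[C@H](CN(C(=O)OC)CC2=O)[C@H]1C | intermediate
9 | methyl (4S,4aS,7R,7aR)-4-hydroxy-4,7-dimethyl-6-methylideneoctahydro-2H-cyclopenta[c]pyridine-2-carboxylate (4-hydroxyl on the concave face) | C=C1C[C@H]2[C@H](CN(C(=O)OC)C[C@@]2(C)O)[C@H]1C | intermediate
10 | spiro-ozonide of 9 (1,2,4-trioxolane spiro-fused at C6, either configuration at the spiro carbon) | C1OOC2(O1)C[C@H]3[C@H](CN(C(=O)OC)C[C@@]3(C)O)[C@H]2C | intermediate (not isolated)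
11 | methyl (4S,4aS,7R,7aS)-4-hydroxy-4,7-dimethyl-6-oxooctahydro-2H-cyclopenta[c]pyridine-2-carboxylate | O=C1C[C@H]2[C@H](CN(C(=O)OC)C[C@@]2(C)O)[C@H]1C | intermediate
12 | methyl (4aS,7R,7aS)-4,7-dimethyl-6-oxo-1,4a,5,6,7,7a-hexahydro-2H-cyclopenta[c]pyridine-2-carboxylate (C3=C4 enecarbamate) | O=C1C[C@H]2[C@H](CN(C(=O)OC)C=C2C)[C@H]1C | intermediate
13 | methyl (4S,4aR,7R,7aS)-4,7-dimethyl-6-oxooctahydro-2H-cyclopenta[c]pyridine-2-carboxylate | O=C1C[C@H]2[C@H](CN(C(=O)OC)C[C@H]2C)[C@H]1C | intermediate
14 | (4S,4aR,6R,7R,7aS)-2,4,7-trimethyloctahydro-1H-cyclopenta[c]pyridin-6-ol (hydroxyl concave, trans to the 7-methyl) | O[C@@H]1C[C@H]2[C@H](CN(C)C[C@H]2C)[C@H]1C | intermediate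
15 | tyrosol, 4-(2-hydroxyethyl)phenol | OCCc1ccc(O)cc1 | starting material
16 | 4-hydroxy-4-(2-hydroxyethyl)cyclohexa-2,5-dien-1-one | O=C1C=CC(O)(CCO)C=C1 | intermediate
17 | 4-hydroxy-4-(2-hydroxyethyl)cyclohexan-1-one | O=C1CCC(O)(CCO)CC1 | intermediate
18 | 1-(2-hydroxyethyl)cyclohexane-r-1,t-4-diol (hydroxyls trans, 4-hydroxyl cis to the chain) | OCC[C@]1(O)CC[C@H](O)CC1 | intermediate
19 | geranyl acetate, (2E)-3,7-dimethylocta-2,6-dien-1-yl acetate | CC(C)=CCC/C(C)=C/COC(C)=O | starting material
20 | (2E,6E)-8-hydroxy-3,7-dimethylocta-2,6-dien-1-yl acetate | OC/C(C)=C/CC/C(C)=C/COC(C)=O | intermediate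
21 | acetoxy enal, (2E,6E)-3,7-dimethyl-8-oxoocta-2,6-dien-1-yl acetate | O=C/C(C)=C/CC/C(C)=C/COC(C)=O | intermediate (not isolated)
22 | (2E,6E)-8-acetoxy-2,6-dimethylocta-2,6-dienoic acid | OC(=O)/C(C)=C/CC/C(C)=C/COC(C)=O | intermediate
23 | 2-(r-1,t-4-dihydroxycyclohexyl)ethyl (2E,6E)-8-acetoxy-2,6-dimethylocta-2,6-dienoate | CC(=O)OC/C=C(\C)CC/C=C(\C)C(=O)OCC[C@]1(O)CC[C@H](O)CC1 | intermediate
24 | 2-[t-4-(tert-butyldimethylsilyloxy)-r-1-hydroxycyclohexyl]ethyl (2E,6E)-8-acetoxy-2,6-dimethylocta-2,6-dienoate | CC(=O)OC/C=C(\C)CC/C=C(\C)C(=O)OCC[C@]1(O)CC[C@H](O[Si](C)(C)C(C)(C)C)CC1 | intermediate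
25 | 2-[t-4-(tert-butyldimethylsilyloxy)-r-1-hydroxycyclohexyl]ethyl (2E,6E)-8-hydroxy-2,6-dimethylocta-2,6-dienoate | OC/C=C(\C)CC/C=C(\C)C(=O)OCC[C@]1(O)CC[C@H](O[Si](C)(C)C(C)(C)C)CC1 | intermediate
26 | enal ester, 2-[t-4-(tert-butyldimethylsilyloxy)-r-1-hydroxycyclohexyl]ethyl (2E,6E)-2,6-dimethyl-8-oxoocta-2,6-dienoate | O=C/C=C(\C)CC/C=C(\C)C(=O)OCC[C@]1(O)CC[C@H](O[Si](C)(C)C(C)(C)C)CC1 | intermediate (not isolated)
27 | (2E,6E)-8-{2-[t-4-(tert-butyldimethylsilyloxy)-r-1-hydroxycyclohexyl]ethoxy}-3,7-dimethyl-8-oxoocta-2,6-dienoic acid | OC(=O)/C=C(\C)CC/C=C(\C)C(=O)OCC[C@]1(O)CC[C@H](O[Si](C)(C)C(C)(C)C)CC1 | intermediate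
28 | 1-{2-[t-4-(tert-butyldimethylsilyloxy)-r-1-hydroxycyclohexyl]ethyl} 8-[(4S,4aR,6S,7R,7aS)-2,4,7-trimethyloctahydro-1H-cyclopenta[c]pyridin-6-yl] (2E,6E)-2,6-dimethylocta-2,6-dienedioate | C/C(=C\C(=O)O[C@H]1C[C@H]2[C@H](CN(C)C[C@H]2C)[C@H]1C)CC/C=C(\C)C(=O)OCC[C@]1(O)CC[C@H](O[Si](C)(C)C(C)(C)C)CC1 | intermediate
29 | CNP0298382.1, 1-[2-(r-1,t-4-dihydroxycyclohexyl)ethyl] 8-[(4S,4aR,6S,7R,7aS)-2,4,7-trimethyloctahydro-1H-cyclopenta[c]pyridin-6-yl] (2E,6E)-2,6-dimethylocta-2,6-dienedioate | C/C(=C\C(=O)O[C@H]1C[C@H]2[C@H](CN(C)C[C@H]2C)[C@H]1C)CC/C=C(\C)C(=O)OCC[C@]1(O)CC[C@H](O)CC1 | target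

Total step count: 22.
Longest linear sequence: 11 steps (steps 1, 2, 3, 6, 7, 8, 9, 10, 11, 21, 22, from furfurylamine 1 to target 29).

Steps most likely to fail

Step 6. The cycloaddition may stall through protodesilylation or β-hydride loss from the donor, the donor termini may not be differentiated, or the ligand may discriminate the two faces of this unactivated cyclic enone poorly. The fallback makes the same two bonds one after the other by established reactions and obtains the absolute configuration by resolution. It sets out from 4 and 7: a TiCl4-mediated Hosomi–Sakurai conjugate allylation (CH2Cl2, −78 °C) should join the γ-carbon of the allylsilane to the enone β-carbon and give racemic methyl 3-[3-(acetoxymethyl)but-3-en-2-yl]-5-oxopiperidine-1-carboxylate F1. An intramolecular Tsuji–Trost alkylation of its ketone through an enamine relay (Pd(PPh3)4, catalytic pyrrolidine, THF) would then close C4a–C5 on the symmetrical 2-substituted allyl unit and give racemic cis-fused methyl 7-methyl-6-methylidene-4-oxooctahydro-2H-cyclopenta[c]pyridine-2-carboxylate F2, with C7 left open as in the main route. Separation of the enantiomers by preparative chromatography on a chiral stationary phase brings the route back at 8.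

Step 9. The hindered concave tertiary hydroxyl may resist sulfamoylation, or the elimination may lose its syn course through an ion pair and run toward C4a, which would endanger that stereocentre. The fallback removes the oxygen by radical deoxygenation instead of elimination and hydrogenation. It sets out from 11: acylation with methyl chlorooxoacetate (pyridine, DMAP, CH2Cl2, 0 °C) should give methyl (4S,4aS,7R,7aS)-4-[(methoxyoxalyl)oxy]-4,7-dimethyl-6-oxooctahydro-2H-cyclopenta[c]pyridine-2-carboxylate F3, and a Barton–McCombie-type reduction (Bu3SnH, AIBN, toluene, 110 °C) would generate the C4 radical, which should take up hydrogen on the convex face. After the methoxide treatment already used in step 10 the route is rejoined at 13.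

Step 21. Activation of the hindered concave hydroxyl may be slow with the weakly acidic enoic acid, and elimination to the cyclopentene may compete with substitution. The fallback separates activation from displacement. It sets out from 14: mesylation (MsCl, Et3N, CH2Cl2, 0 °C) should give (4S,4aR,6R,7R,7aS)-2,4,7-trimethyloctahydro-1H-cyclopenta[c]pyridin-6-yl methanesulfonate F4, and SN2 displacement by acid 27 in the presence of Cs2CO3 (DMF, 50 °C) would invert C6 and come back to the route at 28.

Further compounds
F1 | step 6 | methyl 3-[3-(acetoxymethyl)but-3-en-2-yl]-5-oxopiperidine-1-carboxylate (racemic, both side-chain epimers) | COC(=O)N1CC(C(C)C(=C)COC(C)=O)CC(=O)C1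
F2 | step 6 | racemic cis-fused methyl 7-methyl-6-methylidene-4-oxooctahydro-2H-cyclopenta[c]pyridine-2-carboxylate (C7 open) | C=C1C[C@H]2[C@H](CN(C(=O)OC)CC2=O)C1C.C=C1C[C@@H]2[C@@H](CN(C(=O)OC)CC2=O)C1C
F3 | step 9 | methyl (4S,4aS,7R,7aS)-4-[(methoxyoxalyl)oxy]-4,7-dimethyl-6-oxooctahydro-2H-cyclopenta[c]pyridine-2-carboxylate | O=C1C[C@H]2[C@H](CN(C(=O)OC)C[C@@]2(C)OC(=O)C(=O)OC)[C@H]1C
F4 | step 21 | (4S,4aR,6R,7R,7aS)-2,4,7-trimethyloctahydro-1H-cyclopenta[c]pyridin-6-yl methanesulfonate | CS(=O)(=O)O[C@@H]1C[C@H]2[C@H](CN(C)C[C@H]2C)[C@H]1C
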